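The readings are simulated with constants of no real substance; scatter was added.

The amounts of L were my starting point: Z and X in a closed, stirred flask, read at the same times in each run, with Wednesday's flask still to come.

| flask | Z | X | time |
|---|---|---|---|
| Thursday's | 0.400 M | 0.800 M |  |
| Monday's | 0.200 M | 0.600 M |  |
| Saturday's | 0.400 M | 1.60 M |  |
| Sunday's | 0.200 M | 0.800 M |  |
| Wednesday's | 0.100 M | 0.200 M | 3.7 min |

| run | time / min | [L] / M |
|---|---|---|
| Thursday's run | 0.62 | 0.0657 |
| Thursday's run | 1.2 | 0.0927 |
| Thursday's run | 1.9 | 0.1096 |
| Thursday's run | 2.5 | 0.1162 |
| Thursday's run | 3.1 | 0.1199 |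
| Thursday's run | 3.7 | 0.1200 |
| Monday's run | 0.62 | 0.0244 |
| Monday's run | 1.2 | 0.0381 |
| Monday's run | 1.9 | 0.0420 |
| Monday's run | 2.5 | 0.0459 |
| Monday's run | 3.1 | 0.0489 |
| Monday's run | 3.7 | 0.0484 |
| Saturday's run | 0.62 | 0.1666 |
| Saturday's run | 1.2 | 0.2205 |
| Saturday's run | 1.9 | 0.2488 |
| Saturday's run | 2.5 | 0.2615 |
| Saturday's run | 3.1 | 0.2657 |
| Saturday's run | 3.7 | 0.2687 |
| Sunday's run | 0.62 | 0.0388 |
| Sunday's run | 1.2 | 0.0565 |
| Sunday's run | 1.9 | 0.0668 |
| Sunday's run | 2.5 | 0.0694 |
| Sunday's run | 3.1 | 0.0706 |
| Sunday's run | 3.7 | 0.0712 |

(scatter of a reading: 0.001 M)

1. order of the initial rate in [Z], near the charge of the Thursday's run, the rate being that where two percent of its Z are L (one fixed amount of L, the same in the runs compared)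
2. order of the initial rate in [X], near the charge of the Thursday's run, the rate being that where two percent of its Z are L
3. L in the Wednesday's run at 3.7 min, as a share of the Z charged

- Overall: Z + X -> L.
- Constant volume, constant temperature.
- The analysis sees a species whether free or bound.
- "The second partner" is X.
- An order is taken over about fifteen percent of the charge, up and down.

I read the column of L in Thursday's run first. L stood at 0.0657 M at 0.62 min and at 0.1200 M at 3.7 min, and the last steps were small, so L had levelled off with 0.280 M of the Z charged unturned.

Next I read how quickly Thursday's run closed its gap to its last reading, and then Saturday's. I called the time in which that gap shrinks by a factor of e the working time 0.774 min, read from Thursday's run between 0.62 min and 1.9 min. Saturday's run, with twice the X, gave 0.783 min, so I took the working time as common to these two runs.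

That let me replace each curve by its mean: a flat rate lasting the working time, equal to the last reading divided by that time. Thursday's run came to 0.155 M/min and Sunday's run, with half the Z and the same X, to 0.0919 M/min, on my assumption that the same working time held in Sunday's run. Setting these two side by side, I reckoned an order in Z of 0.753. This is itself a mean over the whole doubling, not the slope at Thursday's charge.

The forecast, made from the same runs, held that something “seems to die at a fixed rate and L stops”. It gave 0.7 for Z, a little below my figure, 1.6 for X, and 4.5% for Wednesday's run.

The flask gave 0.57 for Z, 1.8 for X and 4.63% for Wednesday's run. The forecast's figures for X and Wednesday's run lay within their margins, and its figure for Z did not.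

    Z + 2 X → L + X (2.598 /M²/min)
    X → Wa (0.7200 /min)
    Z + X ⇌ ZX, settled at all times (2.190 /M)

The working time turned Thursday's early rate of 0.14 M/min into 0.110 M, against a last reading of 0.1200 M. It turned Sunday's 0.085 M/min into 0.0658 M, against 0.0712 M. Those two rates also show where the forecast parted from the flask. Sunday's run, with half the Z of Thursday's run, kept 0.60 of its rate, an order of 0.740 across the doubling, higher than the 0.57 at Thursday's charge. The association of Z and X to ZX brings the order at that charge down from 1.0 to 0.57.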